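East, at 0.065 M, levels off near 35.2 % of the charge. North-west, at 0.20 M, levels off near 20.7 %. Each is the mean of that run's last three readings.

| setting | east | west | north-west | cedar | ash |
|---|---|---|---|---|---|
| substrate | 0.065 M | 0.11 M | 0.20 M | 0.20 M | 0.050 M |
| remark | run made earlier | run made earlier | run made earlier |  |  |
| time |  |  |  | 0.50 h | 1.5 h |

- east (time / min: ring / %): 6.00: 20.2; 15.0: 30.5; 30.0: 36.2; 50.0: 34.9; 60.0: 34.4
- west (time / min: ring / %): 5.00: 17.0; 10.0: 23.5; 20.0: 27.5; 30.0: 27.6; 60.0: 27.7
- north-west (time / min: ring / %): 5.00: 13.7; 10.0: 17.8; 20.0: 20.1; 30.0: 19.5; 60.0: 22.5

(scatter of a reading: 1 percentage point)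

- which of the two ends with the higher amount of ring, in percent of the substrate charged ("neither" if they lie within 2 percentage points) (cedar / ash / neither)
- ring at the end, in percent of the substrate charged, cedar
- ring at the end, in percent of the substrate charged, ash

- a reading or a percentage of ring counts all its forms, free or not

We build our reckoning one process at a time.

1. Take the main step alone. Substrate closes to ring and the whole charge ends as ring, whatever its size. The runs disagree.

2. Add a second-order side path. Ring's share now falls as substrate rises. We replace the falling curve by its mean, so the reciprocal of the yield climbs straight with the charge. East and north-west give a slope of 14.7 /M. The line gives west 28.5 %, and its mean reading is 27.6 %. That error of 0.90 percentage points stands against a scatter of 1 point.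

3. Add the rest. East falls 1.8 points after its peak, a weak reading. In east the drain is 0.0360 /h, the fraction of the charge lost as ring per hour after the peak. We assume a zero-order loss, the same amount per hour in each flask. West then loses 1.1 points in 30.0 min, which its scatter hides.

4. For ash, the line gives 38.1 %. Its drain is 0.0468 /h, and from 30.0 min to 1.5 h that takes 4.7 points, leaving 33.4 %. For cedar we take the north-west mean, 20.7 %.

The forecast says 20.5 % for cedar and 40 % for ash, so ash ends higher. Its grounds include “The ring does not visibly decay”. Our ash figure lies lower.

The flask gives 20.9 % for cedar and 33.6 % for ash, so ash ends higher.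

    substrate → ring (k = 0.0790 /min)
    2 substrate → open dimer (k = 1.90 /M/min)
    ring → over-reaction product (k = 0.00830 /min)
    crystals ⇌ ring, rate k4*(cs4 - [ring]) while solid is left; crystals form when [ring] > cs4 (solubility = 6.00 mM, k = 24.0 /min)
    ring ⇌ isomer of the product (K = 0.700, k = 0.0720 /min)

In ash, dissolved ring enters the isomer faster than the over-reaction product, at a forward ratio of 0.12, but that exchange relaxes in 0.0661 h, and the isomer stands at 8.31 % after 0.750 h and 8.40 % at the end. Over that stretch ash's over-reaction product gains 4.5 points and its ring falls 3.7 points, where the drain gives 3.5 points. Left until 2.5 h, the ash flask should drop by the drain to 28.9 %. It gives 27.7 %.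

The numbers in the tables come from a simulation from invented constants, noise included.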